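Locants: flavanone numbering for rings A, C and B. Ring D is the pyran O1''–C2''(CH3)2–C3''=C4'', fused to ring B at C4'–C5'.
Cuts: (1) the two MOM ethers; (2) C2'–CH2 of the 2'-prenyl group (retro-Claisen to the 3'-O-1,1-dimethylallyl ether); (3) C2–C1' between rings C and B; (4) C3''=C4'' back to a C4'' ketone, then C3''–C2'' and O1''–C4' together, which releases acetone and a 2-fluoroacetophenone.
Enabling feature: O1''–C2''(CH3)2 is the C=O of acetone, and C4'' sits on C5', ortho to C4'. With C4'' as a ketone, C3'' is an enolate carbon and F–C4'=C5'–C4''=O is a vinylogous acyl fluoride, so ring B takes up acetone as a two-atom unit, and this fixes which of its two vicinal oxygens belongs to ring D.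
Forward: ring B is bought (fluorine steers the C–H oxygenation to C3'), ring D is annulated onto it, and rings A/C are made separately as a chromone. The halves are joined at C2–C1', the 2'-prenyl group is delivered from O3', and the phenols are freed.
Stereochemistry: the only stereocentre, C2 (S), is set in the joining step by a rhodium/chiral-diene 1,4-addition (catalyst control, Re face of C2). All later steps are neutral or weakly acidic.
Key step: step 4

Assumption: the enantiomer of the chiral diene ligand in step 11 is chosen so that the aryl group reaches the Re face of C2; both enantiomers can be bought.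

Step 1
Reactants: 1 2-methylbut-3-en-2-ol
Product: 3 tert-butyl 2-methylbut-3-en-2-yl carbonate, via lithium alkoxide 2 (not isolated)
Conditions: n-BuLi, THF, 0 °C; Boc2O, 0 → 23 °C
Reagents that add atoms: n-butyllithium, [Li]CCCC (the lithium of 2 only); di-tert-butyl dicarbonate, CC(C)(C)OC(=O)OC(=O)OC(C)(C)C
Why: Acylation of a tertiary lithium alkoxide with Boc2O is a standard mixed-carbonate synthesis, in which tert-butyl carbonate leaves and loses CO2.

Step 2
Reactants: 4 1-(5-bromo-2-fluorophenyl)ethanone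
Product: 6 1-(5-bromo-2-fluoro-3-hydroxyphenyl)ethanone, via pinacol boronate 5 (not isolated)
Conditions: [Ir(OMe)(cod)]2 (1.5 mol %), dtbpy (3 mol %), B2pin2, THF, 70 °C; then 30 % H2O2, pH 7 phosphate buffer, 0 → 23 °C
Reagents that add atoms: bis(pinacolato)diboron, CC1(C)OB(OC1(C)C)B2OC(C)(C)C(C)(C)O2 (the boryl group of 5 only); hydrogen peroxide, OO
Why: Sterically governed iridium-catalysed aromatic C–H borylation with oxidation of the C–B bond in the same flask should hit C3–H, the only ring C–H without a large ortho neighbour (fluorine is small and acidifies it, whereas C4–H lies next to Br and C6–H between Br and acetyl), and ketone, C–Br and C–F are tolerated.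

Step 3
Reactants: 6 1-(5-bromo-2-fluoro-3-hydroxyphenyl)ethanone; 3 tert-butyl 2-methylbut-3-en-2-yl carbonate
Product: 7 1-[5-bromo-2-fluoro-3-(2-methylbut-3-en-2-yloxy)phenyl]ethanone
Conditions: Pd(PPh3)4 (2 mol %), THF, 0 °C
Reagents that add atoms: none
Why: In this Tsuji–Trost O-allylation zerovalent palladium ionises 3 to the 1,1-dimethyl-π-allyl cation and tert-butoxide, which deprotonates 6, and the phenoxide attacks the more substituted terminus under kinetic control at a temperature at which the C–Br bond does not undergo oxidative addition.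

Step 4
Reactants: 7 1-[5-bromo-2-fluoro-3-(2-methylbut-3-en-2-yloxy)phenyl]ethanone; 8 acetone
Product: 11 6-bromo-2,2-dimethyl-8-(2-methylbut-3-en-2-yloxy)chroman-4-one, via lithium enolate 9 (not isolated), via lithium aldolate 10 (not isolated)
Conditions: LiN(SiMe3)2 (1.05 equiv), THF, −78 °C; acetone 8 (5 equiv), −78 °C; DMPU, −78 → 23 °C
Reagents that add atoms: lithium bis(trimethylsilyl)amide, [Li]N([Si](C)(C)C)[Si](C)(C)C (the lithium of 9 and 10 only)
Why: Proposed new method: LiN(SiMe3)2 turns the methyl ketone of 7 into enolate 9, whose carbon (the future C3'') adds to the carbonyl carbon of acetone (C3''–C2'' bond) to give the tertiary alkoxide 10, and this oxygen, the former acetone oxygen, then attacks C4' of ring B and expels fluoride through a Meisenheimer adduct whose charge is carried by the C4'' carbonyl (O1''–C4' bond), a formal anionic [4+2] annulation of the C3''–C4''–C5'–C4' unit with the C=O of acetone. The closest known reaction types are the lithium enolate aldol addition to ketones, the base-mediated closure of 1-(2-fluoroaryl)-1,3-diketones to chromones by intramolecular SNAr, and the Kabbe chromanone synthesis, which joins the same partners but makes the other C–O bond, and the merger into one aldol/SNAr operation with a simple ketone is the unproven part. Ring D closes in a 6-endo-trig addition–elimination on the vinylogous acyl fluoride F–C4'=C5'–C4''=O, and no stereocentre is formed. The ketone–ketone aldol is reversible and unfavourable on warming, but 7 is more acidic than acetone, acetone is present in excess as the only unhindered electrophile, and precipitation of LiF is the only irreversible exit, so retro-aldol merely returns 9 to the pool (Curtin–Hammett funnel), while DMPU loosens the lithium chelate between alkoxide and ketone oxygen that would hold the nucleophile away from C4'. Site selectivity (C–F and not C–Br) follows from the substrate, since only C4' is conjugated with the ketone and within reach of the tethered alkoxide, whereas C1'–Br is meta to the ketone. The hindered non-nucleophilic amide base, the absence of other acidic C–H bonds and the base stability of the tertiary allyl aryl ether secure chemoselectivity.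

Step 5
Reactants: 11 6-bromo-2,2-dimethyl-8-(2-methylbut-3-en-2-yloxy)chroman-4-one
Product: 12 6-bromo-2,2-dimethyl-8-(2-methylbut-3-en-2-yloxy)chroman-4-ol (racemic)
Conditions: NaBH4, MeOH, 0 °C
Reagents that add atoms: none
Why: Borohydride 1,2-reduction of the aryl ketone leaves aryl bromide, alkene and ethers untouched, and the new carbinol centre C4'' is accepted as a racemate because step 6 erases it.

Step 6
Reactants: 12 6-bromo-2,2-dimethyl-8-(2-methylbut-3-en-2-yloxy)chroman-4-ol
Product: 14 6-bromo-2,2-dimethyl-8-(2-methylbut-3-en-2-yloxy)-2H-chromene, via benzylic mesylate 13 (not isolated)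
Conditions: MsCl, Et3N, CH2Cl2, 0 → 23 °C
Reagents that add atoms: methanesulfonyl chloride, CS(=O)(=O)Cl (the mesyl group of 13 only)
Why: Mesylation followed by E1-type elimination should be easy because O1'' stabilises the benzylic cation at C4'', Et3N removes H3'', and the base-only medium spares the acid-labile tertiary allyl aryl ether, so that the ketone helper is gone and C3''=C4'' is in place.

Step 7
Reactants: 14 6-bromo-2,2-dimethyl-8-(2-methylbut-3-en-2-yloxy)-2H-chromene
Product: 17 [2,2-dimethyl-8-(2-methylbut-3-en-2-yloxy)-2H-chromen-6-yl]boronic acid, via aryllithium 15 (not isolated), via lithium borate 16 (not isolated)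
Conditions: n-BuLi, THF, −78 °C; B(OiPr)3, −78 → 0 °C; aq. NH4Cl
Reagents that add atoms: n-butyllithium, [Li]CCCC (the lithium of 15 and 16 only); triisopropyl borate, CC(C)OB(OC(C)C)OC(C)C; water, O
Why: Bromine–lithium exchange, borate trapping and mild hydrolysis form the standard arylboronic acid synthesis, and at −78 °C the chromene and the quaternary allyl ether (no α-hydrogen for a Wittig rearrangement) are inert.

Step 8
Reactants: 18 2,4,6-trihydroxyacetophenone; 19 prenyl bromide (1-bromo-3-methylbut-2-ene)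
Product: 20 1-[2,4,6-trihydroxy-3-(3-methylbut-2-enyl)phenyl]ethanone
Conditions: KOH (1 equiv), H2O, 0 → 23 °C
Reagents that add atoms: none
Why: Nuclear C-prenylation of the ambident phloroglucinol-type phenolate is favoured in water, and since C3 and C5 are equivalent only the degree of alkylation has to be held by stoichiometry.

Step 9
Reactants: 20 1-[2,4,6-trihydroxy-3-(3-methylbut-2-enyl)phenyl]ethanone
Product: 21 1-[2-hydroxy-4,6-bis(methoxymethoxy)-3-(3-methylbut-2-enyl)phenyl]ethanone
Conditions: MOMCl (2.1 equiv), iPr2NEt, CH2Cl2, 0 °C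
Reagents that add atoms: chloromethyl methyl ether, COCCl
Why: In this selective O-alkylation the 4-OH, which is not hydrogen bonded, reacts first and the less hindered 6-OH second, while the 2-OH flanked by prenyl and chelated to the acetyl C=O stays free, which later places the prenyl group at C8.

Step 10
Reactants: 21 1-[2-hydroxy-4,6-bis(methoxymethoxy)-3-(3-methylbut-2-enyl)phenyl]ethanone
Product: 23 5,7-bis(methoxymethoxy)-8-(3-methylbut-2-enyl)-4H-chromen-4-one, via enaminone 22 (not isolated)
Conditions: Me2NCH(OMe)2, toluene, 100 °C; evaporate; AcOH, 60 °C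
Reagents that add atoms: N,N-dimethylformamide dimethyl acetal, COC(OC)N(C)C
Why: Condensation of the methyl ketone with the amide acetal and weak-acid addition–elimination by the free 2-OH (6-endo-trig) is the standard enaminone route to 2,3-unsubstituted chromones, and acetic acid leaves MOM ethers and the prenyl group intact.

Step 11
Reactants: 17 [2,2-dimethyl-8-(2-methylbut-3-en-2-yloxy)-2H-chromen-6-yl]boronic acid; 23 5,7-bis(methoxymethoxy)-8-(3-methylbut-2-enyl)-4H-chromen-4-one
Product: 24 (2S)-2-[2,2-dimethyl-8-(2-methylbut-3-en-2-yloxy)-2H-chromen-6-yl]-5,7-bis(methoxymethoxy)-8-(3-methylbut-2-enyl)chroman-4-one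
Conditions: [RhCl(C2H4)2]2 (2.5 mol %), 2,5-diphenylbicyclo[2.2.2]octa-2,5-diene (5.5 mol %, enantiomer matched to 2S), K3PO4 (0.5 equiv), toluene–H2O, 40 °C
Reagents that add atoms: none
Why: The Hayashi–Miyaura asymmetric 1,4-addition is precedented for arylboronic acids and chromones with rhodium/chiral-diene catalysts, the aryl–rhodium species from 17 (which has no ortho substituent at this stage) adds across C2=C3 with the C2-symmetric diene shielding the Si face so that the aryl group reaches the Re face of C2 and sets 2S, and the weakly basic two-phase medium keeps ring C from opening.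

Step 12
Reactants: 24 (2S)-2-[2,2-dimethyl-8-(2-methylbut-3-en-2-yloxy)-2H-chromen-6-yl]-5,7-bis(methoxymethoxy)-8-(3-methylbut-2-enyl)chroman-4-one
Product: 26 (2S)-2-[8-hydroxy-2,2-dimethyl-7-(3-methylbut-2-enyl)-2H-chromen-6-yl]-5,7-bis(methoxymethoxy)-8-(3-methylbut-2-enyl)chroman-4-one, via ortho-dienone 25 (not isolated)
Conditions: Eu(fod)3 (10 mol %), toluene, 100 °C
Reagents that add atoms: none
Why: In this aromatic Claisen [3,3] rearrangement of a 1,1-dimethylallyl aryl ether the ortho position C4' is blocked by O1'', so the allyl terminus bonds to C2' and dienone 25 (transient sp3 C2') tautomerises to the phenol, which delivers the 2'-prenyl group and the free 3'-OH at once under neutral conditions that do not touch C2.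

Step 13
Reactants: 26 (2S)-2-[8-hydroxy-2,2-dimethyl-7-(3-methylbut-2-enyl)-2H-chromen-6-yl]-5,7-bis(methoxymethoxy)-8-(3-methylbut-2-enyl)chroman-4-one
Product: 27 (2S)-5,7-dihydroxy-2-[8-hydroxy-2,2-dimethyl-7-(3-methylbut-2-enyl)-2H-chromen-6-yl]-8-(3-methylbut-2-enyl)chroman-4-one (target)
Conditions: 3 M aq. HCl, MeOH, 50 °C
Reagents that add atoms: none
Why: Acid-catalysed transacetalisation of aryl MOM ethers in methanol is precedented on prenylated flavanones, short exposure at moderate temperature limits addition of the phenols to the prenyl groups, and ring C is not opened under these conditions, so C2 stays S.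

Compound list
1 | 2-methylbut-3-en-2-ol | C=CC(C)(C)O | starting material
2 | lithium 2-methylbut-3-en-2-olate | [Li+].[O-]C(C)(C)C=C | intermediate
3 | tert-butyl 2-methylbut-3-en-2-yl carbonate | C=CC(C)(C)OC(=O)OC(C)(C)C | intermediate
4 | 1-(5-bromo-2-fluorophenyl)ethanone | CC(=O)c1cc(Br)ccc1F | starting material
5 | 1-[5-bromo-2-fluoro-3-(4,4,5,5-tetramethyl-1,3,2-dioxaborolan-2-yl)phenyl]ethanone | CC(=O)c1cc(Br)cc(B2OC(C)(C)C(C)(C)O2)c1F | intermediate
6 | 1-(5-bromo-2-fluoro-3-hydroxyphenyl)ethanone | CC(=O)c1cc(Br)cc(O)c1F | intermediate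
7 | 1-[5-bromo-2-fluoro-3-(2-methylbut-3-en-2-yloxy)phenyl]ethanone | CC(=O)c1cc(Br)cc(OC(C)(C)C=C)c1F | intermediate
8 | acetone | CC(C)=O | starting material
9 | lithium enolate of 7 | [Li+].[O-]C(=C)c1cc(Br)cc(OC(C)(C)C=C)c1F | intermediate
10 | lithium aldolate (lithium 4-aryl-2-methyl-4-oxobutan-2-olate) | [Li+].[O-]C(C)(C)CC(=O)c1cc(Br)cc(OC(C)(C)C=C)c1F | intermediate
11 | 6-bromo-2,2-dimethyl-8-(2-methylbut-3-en-2-yloxy)chroman-4-one | CC1(C)CC(=O)c2cc(Br)cc(OC(C)(C)C=C)c2O1 | intermediate
12 | 6-bromo-2,2-dimethyl-8-(2-methylbut-3-en-2-yloxy)chroman-4-ol, racemic | CC1(C)CC(O)c2cc(Br)cc(OC(C)(C)C=C)c2O1 | intermediate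
13 | methanesulfonate of 12, racemic | CC1(C)CC(OS(C)(=O)=O)c2cc(Br)cc(OC(C)(C)C=C)c2O1 | intermediate
14 | 6-bromo-2,2-dimethyl-8-(2-methylbut-3-en-2-yloxy)-2H-chromene | CC1(C)C=Cc2cc(Br)cc(OC(C)(C)C=C)c2O1 | intermediate
15 | 6-lithio-2,2-dimethyl-8-(2-methylbut-3-en-2-yloxy)-2H-chromene | [Li]c1cc2C=CC(C)(C)Oc2c(OC(C)(C)C=C)c1 | intermediate
16 | lithium aryl(triisopropoxy)borate | [Li+].CC(C)O[B-](OC(C)C)(OC(C)C)c1cc2C=CC(C)(C)Oc2c(OC(C)(C)C=C)c1 | intermediate
17 | [2,2-dimethyl-8-(2-methylbut-3-en-2-yloxy)-2H-chromen-6-yl]boronic acid | OB(O)c1cc2C=CC(C)(C)Oc2c(OC(C)(C)C=C)c1 | intermediate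
18 | 2,4,6-trihydroxyacetophenone | CC(=O)c1c(O)cc(O)cc1O | starting material
19 | prenyl bromide | CC(C)=CCBr | starting material
20 | 1-[2,4,6-trihydroxy-3-(3-methylbut-2-enyl)phenyl]ethanone | CC(=O)c1c(O)cc(O)c(CC=C(C)C)c1O | intermediate
21 | 1-[2-hydroxy-4,6-bis(methoxymethoxy)-3-(3-methylbut-2-enyl)phenyl]ethanone | CC(=O)c1c(O)c(CC=C(C)C)c(OCOC)cc1OCOC | intermediate
22 | (E)-3-(dimethylamino)-1-[2-hydroxy-4,6-bis(methoxymethoxy)-3-(3-methylbut-2-enyl)phenyl]prop-2-en-1-one | CN(C)/C=C/C(=O)c1c(O)c(CC=C(C)C)c(OCOC)cc1OCOC | intermediate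
23 | 5,7-bis(methoxymethoxy)-8-(3-methylbut-2-enyl)-4H-chromen-4-one | O=c1ccoc2c(CC=C(C)C)c(OCOC)cc(OCOC)c12 | intermediate
24 | (2S)-2-[2,2-dimethyl-8-(2-methylbut-3-en-2-yloxy)-2H-chromen-6-yl]-5,7-bis(methoxymethoxy)-8-(3-methylbut-2-enyl)chroman-4-one | C=CC(C)(C)Oc1cc([C@@H]2CC(=O)c3c(OCOC)cc(OCOC)c(CC=C(C)C)c3O2)cc4C=CC(C)(C)Oc14 | intermediate
25 | ortho-dienone from the [3,3] shift (C3'=O, sp3 C2' bearing H and prenyl, configuration at C2' undefined, 2S) | CC(C)=CCC1C(=O)C2=C(C=CC(C)(C)O2)C=C1[C@@H]3CC(=O)c4c(OCOC)cc(OCOC)c(CC=C(C)C)c4O3 | intermediate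
26 | (2S)-2-[8-hydroxy-2,2-dimethyl-7-(3-methylbut-2-enyl)-2H-chromen-6-yl]-5,7-bis(methoxymethoxy)-8-(3-methylbut-2-enyl)chroman-4-one | CC(C)=CCc1c([C@@H]2CC(=O)c3c(OCOC)cc(OCOC)c(CC=C(C)C)c3O2)cc2c(c1O)OC(C)(C)C=C2 | intermediate
27 | (2S)-5,7-dihydroxy-2-[8-hydroxy-2,2-dimethyl-7-(3-methylbut-2-enyl)-2H-chromen-6-yl]-8-(3-methylbut-2-enyl)chroman-4-one | CC(C)=CCc1c([C@@H]2CC(=O)c3c(O)cc(O)c(CC=C(C)C)c3O2)cc2c(c1O)OC(C)(C)C=C2 | target

Total step count: 13.
Longest linear sequence: 9 steps (steps 2, 3, 4, 5, 6, 7, 11, 12, 13, from 4 to 27).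

Steps most likely to fail

Step 4. Retro-aldol cleavage of the alkoxide may outrun ring closure on warming. Self-condensation of acetone or loss of hydroxide from the aldolate may also use up the base. The fallback uses known chemistry and puts the ring oxygen on ring B first. Starting from 7, the activated fluoride is displaced by hydroxide (KOH, DMSO–H2O, 80 °C, SNAr ortho to the ketone) to give 1-[5-bromo-2-hydroxy-3-(2-methylbut-3-en-2-yloxy)phenyl]ethanone F1. A Kabbe condensation of this phenol with acetone 8 (pyrrolidine, MeOH, 60 °C; enamine aldol condensation, then oxa-Michael closure) comes back to the route at 11.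

Step 11. Slow insertion of the electron-rich, 5-alkoxylated chromone may let protodeboronation of 17 take over. The aryl–rhodium species may also add to the terminal alkene of the allyl ether, or base may open ring C and erode the configuration. The fallback is an aldol union followed by resolution.
- Starting from 14, bromine–lithium exchange (n-BuLi, THF, −78 °C) and DMF give 2,2-dimethyl-8-(2-methylbut-3-en-2-yloxy)-2H-chromene-6-carbaldehyde F2.
- Claisen–Schmidt condensation of this aldehyde with 21 (KOH, EtOH) gives (E)-3-[2,2-dimethyl-8-(2-methylbut-3-en-2-yloxy)-2H-chromen-6-yl]-1-[2-hydroxy-4,6-bis(methoxymethoxy)-3-(3-methylbut-2-enyl)phenyl]prop-2-en-1-one F3.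
- NaOAc in refluxing EtOH closes ring C to the racemic 2-[2,2-dimethyl-8-(2-methylbut-3-en-2-yloxy)-2H-chromen-6-yl]-5,7-bis(methoxymethoxy)-8-(3-methylbut-2-enyl)chroman-4-one F4.
- A Noyori–Ikariya transfer hydrogenation is run as a kinetic resolution (RuCl(p-cymene)[TsDPEN], the enantiomer that consumes the 2R ketone, HCO2H–Et3N, EtOAc). It reduces the 2R ketone to the cis alcohol (2R,4R)-2-[2,2-dimethyl-8-(2-methylbut-3-en-2-yloxy)-2H-chromen-6-yl]-5,7-bis(methoxymethoxy)-8-(3-methylbut-2-enyl)chroman-4-ol F5, which is separated. The 2S ketone is left behind, and the fallback comes back to the route at 24.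

Step 12. The Lewis acid or heat may ionise the tertiary allyl ether with loss of the C5 unit. The [3,3] shift into C2', next to the bulky C1' substituent, may be slow, or prolonged heating may open ring C and erode C2. The fallback moves the rearrangement to an early achiral stage.
- Starting from 14, heating in toluene at 120 °C gives 6-bromo-2,2-dimethyl-7-(3-methylbut-2-enyl)-2H-chromen-8-ol F6. C8a is blocked, so only C7 can accept the allyl terminus.
- MOMCl and iPr2NEt give 6-bromo-8-(methoxymethoxy)-2,2-dimethyl-7-(3-methylbut-2-enyl)-2H-chromene F7.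
- Bromine–lithium exchange and B(OiPr)3 give [8-(methoxymethoxy)-2,2-dimethyl-7-(3-methylbut-2-enyl)-2H-chromen-6-yl]boronic acid F8.
- The rhodium-catalysed 1,4-addition to 23 under the conditions of step 11 gives (2S)-5,7-bis(methoxymethoxy)-2-[8-(methoxymethoxy)-2,2-dimethyl-7-(3-methylbut-2-enyl)-2H-chromen-6-yl]-8-(3-methylbut-2-enyl)chroman-4-one F9.
- HCl in MeOH as in step 13 comes back to the route at 27.

Further compounds
F1 | step 4 | 1-[5-bromo-2-hydroxy-3-(2-methylbut-3-en-2-yloxy)phenyl]ethanone | CC(=O)c1cc(Br)cc(OC(C)(C)C=C)c1O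
F2 | step 11 | 2,2-dimethyl-8-(2-methylbut-3-en-2-yloxy)-2H-chromene-6-carbaldehyde | O=Cc1cc2C=CC(C)(C)Oc2c(OC(C)(C)C=C)c1
F3 | step 11 | (E)-3-[2,2-dimethyl-8-(2-methylbut-3-en-2-yloxy)-2H-chromen-6-yl]-1-[2-hydroxy-4,6-bis(methoxymethoxy)-3-(3-methylbut-2-enyl)phenyl]prop-2-en-1-one | C=CC(C)(C)Oc1cc(/C=C/C(=O)c2c(O)c(CC=C(C)C)c(OCOC)cc2OCOC)cc3C=CC(C)(C)Oc13
F4 | step 11 | racemic 2-[2,2-dimethyl-8-(2-methylbut-3-en-2-yloxy)-2H-chromen-6-yl]-5,7-bis(methoxymethoxy)-8-(3-methylbut-2-enyl)chroman-4-one | C=CC(C)(C)Oc1cc(C2CC(=O)c3c(OCOC)cc(OCOC)c(CC=C(C)C)c3O2)cc4C=CC(C)(C)Oc14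
F5 | step 11 | (2R,4R)-2-[2,2-dimethyl-8-(2-methylbut-3-en-2-yloxy)-2H-chromen-6-yl]-5,7-bis(methoxymethoxy)-8-(3-methylbut-2-enyl)chroman-4-ol | C=CC(C)(C)Oc1cc([C@H]2C[C@@H](O)c3c(OCOC)cc(OCOC)c(CC=C(C)C)c3O2)cc4C=CC(C)(C)Oc14
F6 | step 12 | 6-bromo-2,2-dimethyl-7-(3-methylbut-2-enyl)-2H-chromen-8-ol | CC(C)=CCc1c(Br)cc2C=CC(C)(C)Oc2c1O
F7 | step 12 | 6-bromo-8-(methoxymethoxy)-2,2-dimethyl-7-(3-methylbut-2-enyl)-2H-chromene | COCOc1c(CC=C(C)C)c(Br)cc2C=CC(C)(C)Oc12
F8 | step 12 | [8-(methoxymethoxy)-2,2-dimethyl-7-(3-methylbut-2-enyl)-2H-chromen-6-yl]boronic acid | COCOc1c(CC=C(C)C)c(B(O)O)cc2C=CC(C)(C)Oc12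
F9 | step 12 | (2S)-5,7-bis(methoxymethoxy)-2-[8-(methoxymethoxy)-2,2-dimethyl-7-(3-methylbut-2-enyl)-2H-chromen-6-yl]-8-(3-methylbut-2-enyl)chroman-4-one | COCOc1c(CC=C(C)C)c([C@@H]2CC(=O)c3c(OCOC)cc(OCOC)c(CC=C(C)C)c3O2)cc4C=CC(C)(C)Oc14
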